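**Retrosynthetic overview**
- Ring C is closed last: kurarinone ⇐ 2'-hydroxychalcone (kuraridin) by oxa-Michael closure; rings A and B are bought as aromatics.
- Chalcone ⇐ ortho-lithiated lavandulyl arene + ring-B cinnamoyl Weinreb amide.
- Lavandulyl chain ⇐ (R)-2-(arylmethyl)hex-4-enoic acid: CO2H → C(CH3)=CH2 (MeLi, then methylenation) and crotyl → prenyl (cross-metathesis).
- Key disconnection: the C2''–C3'' bond at the lavandulyl stereocentre, made by Ireland–Claisen [3,3] rearrangement of an (R)-but-3-en-2-yl 3-arylpropanoate with 1,3-chirality transfer from the bought alcohol.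
- Ester ⇐ 5-methoxyresorcinol (bis-MOM ether, directed metalation, β-propiolactone) + (R)-but-3-en-2-ol.

Assumption: (R)-but-3-en-2-ol is bought enantiopure. C2 cannot be relayed from the remote lavandulyl centre, so ring closure gives both C2 epimers in about equal amounts. The (2S) epimer is collected by separating the two diastereomers, and the (2R) epimer is returned to the equilibrating ring-closure conditions. Phenoxide and carboxylate salts that are only protonated on work-up are not numbered.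

**Step 1**
Reactants: 1 5-methoxybenzene-1,3-diol (5-methoxyresorcinol)
Product: 2 1-methoxy-3,5-bis(methoxymethoxy)benzene
Conditions: NaH, MOMCl, DMF, 0 °C → rt
Reagents that add atoms: chloromethyl methyl ether (MOMCl), COCCl
Why: Double Williamson O-alkylation (MOM protection) of the two phenoxides; the MOM ethers later direct both lithiations.

**Step 2**
Reactants: 2 1-methoxy-3,5-bis(methoxymethoxy)benzene; 3 oxetan-2-one (β-propiolactone)
Product: 6 3-[4-methoxy-2,6-bis(methoxymethoxy)phenyl]propanoic acid, via aryllithium 4 (not isolated), via arylmagnesium bromide 5 (not isolated)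
Conditions: n-BuLi, THF, 0 °C; MgBr2·OEt2; CuBr·SMe2 (10 mol %), 3, −30 → 0 °C; then 1 M HCl, 0 °C
Reagents that add atoms: none
Why: Directed ortho-metalation takes place at the position flanked by both MOM ethers, and after transmetalation the copper-catalysed Grignard reagent opens β-propiolactone by SN2 attack at the O–CH2 carbon to give the 3-arylpropanoic acid.

**Step 3**
Reactants: 6 3-[4-methoxy-2,6-bis(methoxymethoxy)phenyl]propanoic acid; 7 (2R)-but-3-en-2-ol
Product: 8 (2R)-but-3-en-2-yl 3-[4-methoxy-2,6-bis(methoxymethoxy)phenyl]propanoate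
Conditions: DCC, DMAP (cat.), CH2Cl2, 0 °C → rt
Reagents that add atoms: none
Why: Steglich esterification acylates the carbinol oxygen without touching its C–O bond, so the (R) configuration of 7 is kept.

**Step 4**
Reactants: 8 (2R)-but-3-en-2-yl 3-[4-methoxy-2,6-bis(methoxymethoxy)phenyl]propanoate
Product: 12 (2R,4E)-2-{[4-methoxy-2,6-bis(methoxymethoxy)phenyl]methyl}hex-4-enoic acid, via lithium enolate 9 (not isolated), via silyl ketene acetal 10 (not isolated), via trimethylsilyl ester 11 (not isolated)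
Conditions: LiN(i-Pr)2, Me3SiCl, Et3N, THF, −78 °C → 60 °C; then H2O
Reagents that add atoms: none
Why: Ireland–Claisen [3,3]-sigmatropic rearrangement: kinetic deprotonation in THF gives the enolate with CH2Ar trans to O–Li, and the chair transition state with the carbinol methyl equatorial forms the new C–C bond on one face only, so the (R) carbinol centre is traded for the (R) centre at C2 and an (E)-alkene (1,3-chirality transfer).

**Step 5**
Reactants: 12 (2R,4E)-2-{[4-methoxy-2,6-bis(methoxymethoxy)phenyl]methyl}hex-4-enoic acid; 13 2-methylbut-2-ene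
Product: 14 (2R)-2-{[4-methoxy-2,6-bis(methoxymethoxy)phenyl]methyl}-5-methylhex-4-enoic acid
Conditions: 13 (excess), second-generation Grubbs catalyst RuCl2(=CHPh)(PCy3)(H2IMes) (5 mol %), CH2Cl2, 40 °C
Reagents that add atoms: none
Why: Olefin cross-metathesis with excess 2-methylbut-2-ene swaps the ethylidene end of the crotyl group for isopropylidene (prenyl) and does not involve the stereocentre.

**Step 6**
Reactants: 14 (2R)-2-{[4-methoxy-2,6-bis(methoxymethoxy)phenyl]methyl}-5-methylhex-4-enoic acid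
Product: 16 (3R)-3-{[4-methoxy-2,6-bis(methoxymethoxy)phenyl]methyl}-6-methylhept-5-en-2-one, via dilithium gem-diolate 15 (not isolated)
Conditions: MeLi (3 equiv), Et2O, 0 °C → rt; then inverse quench into H2O, 0 °C
Reagents that add atoms: methyllithium, [Li]C
Why: Addition of MeLi to the lithium carboxylate gives a gem-diolate that collapses to the methyl ketone only on work-up, which prevents over-addition and leaves the α-stereocentre untouched.

**Step 7**
Reactants: 16 (3R)-3-{[4-methoxy-2,6-bis(methoxymethoxy)phenyl]methyl}-6-methylhept-5-en-2-one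
Product: 17 5-methoxy-1,3-bis(methoxymethoxy)-2-[(2R)-5-methyl-2-(prop-1-en-2-yl)hex-4-en-1-yl]benzene
Conditions: Cp2TiMe2, toluene, 70 °C, dark
Reagents that add atoms: dimethyltitanocene, C[Ti](C)(C1C=CC=C1)C1C=CC=C1
Why: Petasis methylenation with the non-basic titanium methylidene turns the epimerisable α-branched ketone into the isopropenyl group with the stereocentre intact, completing the (R)-lavandulyl chain.

**Step 8**
Reactants: 18 2,4-dihydroxybenzaldehyde
Product: 19 2,4-bis(methoxymethoxy)benzaldehyde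
Conditions: NaH, MOMCl, DMF, 0 °C → rt
Reagents that add atoms: chloromethyl methyl ether (MOMCl), COCCl
Why: Double Williamson O-alkylation (MOM protection) of both phenols.

**Step 9**
Reactants: 19 2,4-bis(methoxymethoxy)benzaldehyde; 20 diethyl {2-[methoxy(methyl)amino]-2-oxoethyl}phosphonate
Product: 22 (2E)-3-[2,4-bis(methoxymethoxy)phenyl]-N-methoxy-N-methylprop-2-enamide, via sodium phosphonate carbanion 21 (not isolated)
Conditions: NaH, THF, 0 °C → rt; then dil. HCl (pH 5)
Reagents that add atoms: none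
Why: Horner–Wadsworth–Emmons olefination of the aldehyde with the stabilised phosphonate anion gives the (E)-enamide.

**Step 10**
Reactants: 17 5-methoxy-1,3-bis(methoxymethoxy)-2-[(2R)-5-methyl-2-(prop-1-en-2-yl)hex-4-en-1-yl]benzene; 22 (2E)-3-[2,4-bis(methoxymethoxy)phenyl]-N-methoxy-N-methylprop-2-enamide
Product: 25 (2E)-3-[2,4-bis(methoxymethoxy)phenyl]-1-{6-methoxy-2,4-bis(methoxymethoxy)-3-[(2R)-5-methyl-2-(prop-1-en-2-yl)hex-4-en-1-yl]phenyl}prop-2-en-1-one, via aryllithium 23 (not isolated), via lithium tetrahedral adduct 24 (not isolated)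
Conditions: n-BuLi, TMEDA, THF, 0 °C; then 22, −78 → 0 °C; then H2O
Reagents that add atoms: none
Why: Directed ortho-metalation at either of the two equivalent ring C–H positions, each flanked by OMOM and OMe, followed by acylation with the Weinreb amide, whose chelated tetrahedral adduct prevents a second addition, gives the (E)-chalcone.

**Step 11**
Reactants: 25 (2E)-3-[2,4-bis(methoxymethoxy)phenyl]-1-{6-methoxy-2,4-bis(methoxymethoxy)-3-[(2R)-5-methyl-2-(prop-1-en-2-yl)hex-4-en-1-yl]phenyl}prop-2-en-1-one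
Product: 28 kurarinone [(2S)-2-(2,4-dihydroxyphenyl)-7-hydroxy-5-methoxy-8-[(2R)-5-methyl-2-(prop-1-en-2-yl)hex-4-en-1-yl]-2,3-dihydro-4H-chromen-4-one], via kuraridin 26 (not isolated), via kurarinone C2 epimer 27 (not isolated)
Conditions: 3 M HCl, MeOH–THF, 50 °C, dark; then NaOAc, EtOH, reflux; preparative HPLC (C18) to collect 28; the fraction rich in 27 is returned unpurified to NaOAc, EtOH, reflux and separated again
Reagents that add atoms: none
Why: Acid-catalysed acetal cleavage frees the four phenols and the 2'-OH closes ring C by intramolecular oxa-Michael addition (chalcone–flavanone isomerisation) without facial control, so the (2S) flavanone 28 and its (2R) epimer 27 form in about equal amounts as separable diastereomers, and 27 is converted into 28 by retro-oxa-Michael opening to 26 and reclosure when its fraction is put back under the NaOAc conditions.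

**Compound list**
1 | 5-methoxybenzene-1,3-diol (5-methoxyresorcinol) | COc1cc(O)cc(O)c1 | starting material
2 | 1-methoxy-3,5-bis(methoxymethoxy)benzene | COCOc1cc(OC)cc(OCOC)c1 | intermediate
3 | oxetan-2-one (β-propiolactone) | O=C1CCO1 | starting material
4 | [4-methoxy-2,6-bis(methoxymethoxy)phenyl]lithium | [Li]c1c(OCOC)cc(OC)cc1OCOC | intermediate
5 | [4-methoxy-2,6-bis(methoxymethoxy)phenyl]magnesium bromide | Br[Mg]c1c(OCOC)cc(OC)cc1OCOC | intermediate
6 | 3-[4-methoxy-2,6-bis(methoxymethoxy)phenyl]propanoic acid | OC(=O)CCc1c(OCOC)cc(OC)cc1OCOC | intermediate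
7 | (2R)-but-3-en-2-ol | C=C[C@@H](C)O | starting material
8 | (2R)-but-3-en-2-yl 3-[4-methoxy-2,6-bis(methoxymethoxy)phenyl]propanoate | C=C[C@@H](C)OC(=O)CCc1c(OCOC)cc(OC)cc1OCOC | intermediate
9 | lithium enolate of 8 (CH2Ar cis to the allyloxy oxygen, trans to O–Li) | C=C[C@@H](C)O/C(=C\Cc1c(OCOC)cc(OC)cc1OCOC)O[Li] | intermediate
10 | trimethylsilyl ketene acetal of 8 (same geometry, E) | C=C[C@@H](C)O/C(=C\Cc1c(OCOC)cc(OC)cc1OCOC)O[Si](C)(C)C | intermediate
11 | trimethylsilyl (2R,4E)-2-{[4-methoxy-2,6-bis(methoxymethoxy)phenyl]methyl}hex-4-enoate | C[Si](C)(C)OC(=O)[C@H](C/C=C/C)Cc1c(OCOC)cc(OC)cc1OCOC | intermediate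
12 | (2R,4E)-2-{[4-methoxy-2,6-bis(methoxymethoxy)phenyl]methyl}hex-4-enoic acid | OC(=O)[C@H](C/C=C/C)Cc1c(OCOC)cc(OC)cc1OCOC | intermediate
13 | 2-methylbut-2-ene | CC=C(C)C | starting material
14 | (2R)-2-{[4-methoxy-2,6-bis(methoxymethoxy)phenyl]methyl}-5-methylhex-4-enoic acid | OC(=O)[C@H](CC=C(C)C)Cc1c(OCOC)cc(OC)cc1OCOC | intermediate
15 | dilithium (3R)-3-{[4-methoxy-2,6-bis(methoxymethoxy)phenyl]methyl}-6-methylhept-5-ene-2,2-diolate | CC(O[Li])(O[Li])[C@H](CC=C(C)C)Cc1c(OCOC)cc(OC)cc1OCOC | intermediate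
16 | (3R)-3-{[4-methoxy-2,6-bis(methoxymethoxy)phenyl]methyl}-6-methylhept-5-en-2-one | CC(=O)[C@H](CC=C(C)C)Cc1c(OCOC)cc(OC)cc1OCOC | intermediate
17 | 5-methoxy-1,3-bis(methoxymethoxy)-2-[(2R)-5-methyl-2-(prop-1-en-2-yl)hex-4-en-1-yl]benzene | C=C(C)[C@H](CC=C(C)C)Cc1c(OCOC)cc(OC)cc1OCOC | intermediate
18 | 2,4-dihydroxybenzaldehyde | O=Cc1ccc(O)cc1O | starting material
19 | 2,4-bis(methoxymethoxy)benzaldehyde | O=Cc1ccc(OCOC)cc1OCOC | intermediate
20 | diethyl {2-[methoxy(methyl)amino]-2-oxoethyl}phosphonate | CCOP(=O)(CC(=O)N(C)OC)OCC | starting material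
21 | sodium salt of the carbanion of 20 | [Na+].CCOP(=O)(OCC)[CH-]C(=O)N(C)OC | intermediate
22 | (2E)-3-[2,4-bis(methoxymethoxy)phenyl]-N-methoxy-N-methylprop-2-enamide | CON(C)C(=O)/C=C/c1ccc(OCOC)cc1OCOC | intermediate
23 | {6-methoxy-2,4-bis(methoxymethoxy)-3-[(2R)-5-methyl-2-(prop-1-en-2-yl)hex-4-en-1-yl]phenyl}lithium | C=C(C)[C@H](CC=C(C)C)Cc1c(OCOC)cc(OC)c([Li])c1OCOC | intermediate
24 | lithium tetrahedral adduct of 23 with 22 (C–OLi, N(OMe)Me; both configurations at the new carbon) | C=C(C)[C@H](CC=C(C)C)Cc1c(OCOC)cc(OC)c(C(O[Li])(/C=C/c2ccc(OCOC)cc2OCOC)N(C)OC)c1OCOC | intermediate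
25 | (2E)-3-[2,4-bis(methoxymethoxy)phenyl]-1-{6-methoxy-2,4-bis(methoxymethoxy)-3-[(2R)-5-methyl-2-(prop-1-en-2-yl)hex-4-en-1-yl]phenyl}prop-2-en-1-one | C=C(C)[C@H](CC=C(C)C)Cc1c(OCOC)cc(OC)c(C(=O)/C=C/c2ccc(OCOC)cc2OCOC)c1OCOC | intermediate
26 | kuraridin, (2E)-3-(2,4-dihydroxyphenyl)-1-{2,4-dihydroxy-6-methoxy-3-[(2R)-5-methyl-2-(prop-1-en-2-yl)hex-4-en-1-yl]phenyl}prop-2-en-1-one | C=C(C)[C@H](CC=C(C)C)Cc1c(O)cc(OC)c(C(=O)/C=C/c2ccc(O)cc2O)c1O | intermediate
27 | C2 epimer of kurarinone, (2R)-2-(2,4-dihydroxyphenyl)-7-hydroxy-5-methoxy-8-[(2R)-5-methyl-2-(prop-1-en-2-yl)hex-4-en-1-yl]-2,3-dihydro-4H-chromen-4-one | C=C(C)[C@H](CC=C(C)C)Cc1c(O)cc(OC)c2c1O[C@@H](c1ccc(O)cc1O)CC2=O | intermediate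
28 | kurarinone, (2S)-2-(2,4-dihydroxyphenyl)-7-hydroxy-5-methoxy-8-[(2R)-5-methyl-2-(prop-1-en-2-yl)hex-4-en-1-yl]-2,3-dihydro-4H-chromen-4-one | C=C(C)[C@H](CC=C(C)C)Cc1c(O)cc(OC)c2c1O[C@H](c1ccc(O)cc1O)CC2=O | target

**Step count**
Total: 11 steps. Longest linear sequence: 9 steps (steps 1–7, 10, 11).

**Steps most likely to fail, with fallbacks**

Step 4. The enantiomeric ratio of 12 is capped by the enolate geometry (typically about 94:6 for LiN(i-Pr)2 in THF) and by the chair preference, and it carries through to the final ee. The fallback is an Eschenmoser–Claisen variant, still a [3,3] shift from the same bought alcohol, in which the ketene N,O-acetal geometry is fixed by allylic strain instead of by a kinetic deprotonation. It sets out from acid 6. Amide formation (Me2NH, DCC) gives N,N-dimethyl-3-[4-methoxy-2,6-bis(methoxymethoxy)phenyl]propanamide F1. O-Methylation (Me3OBF4) followed by NaOMe gives the amide dimethyl acetal F2. Heating F2 with alcohol 7 (xylene, 140 °C) exchanges one methoxy group, loses methanol to the ketene N,O-acetal F3 (CH2Ar cis to the allyloxy oxygen) and rearranges it to the (2R,4E)-N,N-dimethylhex-4-enamide F4. Cross-metathesis with 13 as in step 5 gives the prenyl amide F5. MeLi (THF, −78 → 0 °C) adds once to give the lithium hemiaminal adduct F6, which collapses on work-up to ketone 16, where the route is rejoined.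

Step 10. The aryllithium is flanked by two ortho substituents and may add sluggishly to the cinnamoyl Weinreb amide or attack it in a conjugate sense. The fallback builds the enone in two stages by acetylation and Claisen–Schmidt condensation. It sets out from aryllithium 23 (made from 17 as in step 10). N-Methoxy-N-methylacetamide gives, through the lithium adduct F7, the acetophenone F8. KOH in EtOH with aldehyde 19 gives the aldol adduct F9, which dehydrates in the same pot to chalcone 25, where the route is rejoined.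

Step 11. Protic acid may add the free phenols across the lavandulyl double bonds, the free 2-hydroxy group on ring B may divert the chalcone towards a flavylium salt, and the C2 epimers of the free tetraphenol may be hard to separate. The fallback closes ring C before the phenols are unmasked and removes the remaining MOM groups without protic acid. It sets out from 25. Dilute HCl in MeOH at 0 °C removes only the carbonyl-flanked 2'-MOM group and gives the 2'-hydroxychalcone F10. NaOAc in EtOH at reflux closes ring C to the tri-MOM flavanones, the (2S) isomer F11 and the (2R) isomer F12, which are separated by chromatography at this lipophilic stage, with F12 recycled through the NaOAc step. Me3SiOTf with 2,2'-bipyridyl (CH3CN, 0 °C) converts the aryl MOM ethers of F11 into the tris(trimethylsilyl) ether F13, and water then gives 28, where the route is rejoined.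

**Further compounds**
F1 | step 4 | N,N-dimethyl-3-[4-methoxy-2,6-bis(methoxymethoxy)phenyl]propanamide | CN(C)C(=O)CCc1c(OCOC)cc(OC)cc1OCOC
F2 | step 4 | 1,1-dimethoxy-3-[4-methoxy-2,6-bis(methoxymethoxy)phenyl]-N,N-dimethylpropan-1-amine | COC(OC)(CCc1c(OCOC)cc(OC)cc1OCOC)N(C)C
F3 | step 4 | ketene N,O-acetal of F1 with (2R)-but-3-en-2-ol (CH2Ar cis to the allyloxy oxygen) | C=C[C@@H](C)O/C(=C\Cc1c(OCOC)cc(OC)cc1OCOC)N(C)C
F4 | step 4 | (2R,4E)-2-{[4-methoxy-2,6-bis(methoxymethoxy)phenyl]methyl}-N,N-dimethylhex-4-enamide | CN(C)C(=O)[C@H](C/C=C/C)Cc1c(OCOC)cc(OC)cc1OCOC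
F5 | step 4 | (2R)-2-{[4-methoxy-2,6-bis(methoxymethoxy)phenyl]methyl}-N,N,5-trimethylhex-4-enamide | CN(C)C(=O)[C@H](CC=C(C)C)Cc1c(OCOC)cc(OC)cc1OCOC
F6 | step 4 | lithium hemiaminal adduct of F5 with MeLi | CC(O[Li])(N(C)C)[C@H](CC=C(C)C)Cc1c(OCOC)cc(OC)cc1OCOC
F7 | step 10 | lithium tetrahedral adduct of 23 with N-methoxy-N-methylacetamide | C=C(C)[C@H](CC=C(C)C)Cc1c(OCOC)cc(OC)c(C(C)(O[Li])N(C)OC)c1OCOC
F8 | step 10 | 1-{6-methoxy-2,4-bis(methoxymethoxy)-3-[(2R)-5-methyl-2-(prop-1-en-2-yl)hex-4-en-1-yl]phenyl}ethan-1-one | C=C(C)[C@H](CC=C(C)C)Cc1c(OCOC)cc(OC)c(C(C)=O)c1OCOC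
F9 | step 10 | 3-[2,4-bis(methoxymethoxy)phenyl]-3-hydroxy-1-{6-methoxy-2,4-bis(methoxymethoxy)-3-[(2R)-5-methyl-2-(prop-1-en-2-yl)hex-4-en-1-yl]phenyl}propan-1-one (both carbinol epimers) | C=C(C)[C@H](CC=C(C)C)Cc1c(OCOC)cc(OC)c(C(=O)CC(O)c2ccc(OCOC)cc2OCOC)c1OCOC
F10 | step 11 | (2E)-3-[2,4-bis(methoxymethoxy)phenyl]-1-{2-hydroxy-6-methoxy-4-(methoxymethoxy)-3-[(2R)-5-methyl-2-(prop-1-en-2-yl)hex-4-en-1-yl]phenyl}prop-2-en-1-one | C=C(C)[C@H](CC=C(C)C)Cc1c(OCOC)cc(OC)c(C(=O)/C=C/c2ccc(OCOC)cc2OCOC)c1O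
F11 | step 11 | (2S)-2-[2,4-bis(methoxymethoxy)phenyl]-5-methoxy-7-(methoxymethoxy)-8-[(2R)-5-methyl-2-(prop-1-en-2-yl)hex-4-en-1-yl]-2,3-dihydro-4H-chromen-4-one | C=C(C)[C@H](CC=C(C)C)Cc1c(OCOC)cc(OC)c2c1O[C@H](c1ccc(OCOC)cc1OCOC)CC2=O
F12 | step 11 | (2R)-epimer of F11 | C=C(C)[C@H](CC=C(C)C)Cc1c(OCOC)cc(OC)c2c1O[C@@H](c1ccc(OCOC)cc1OCOC)CC2=O
F13 | step 11 | tris(trimethylsilyl) ether of kurarinone (7-O, 2'-O, 4'-O) | C=C(C)[C@H](CC=C(C)C)Cc1c(O[Si](C)(C)C)cc(OC)c2c1O[C@H](c1ccc(O[Si](C)(C)C)cc1O[Si](C)(C)C)CC2=O
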